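The target is read as a folded, oxidised retinoid: ring A with C6 comes from (4R,6R)-actinol, which supplies the C2 stereocentre, and C7–C9 with the side chain from geraniol. Everything rests on the C9–C10 bond of ring B (C5–C6–C7–C8–C9–C10). With C6 as a ketone, the quaternary C10 is the β-carbon of a ring-A enone and the methyl-bearing C8=C9 olefin lies five atoms away, so a Lewis-acid cation–olefin cyclisation of the monocyclic β-cyclogeranyl-type ketone 13 closes ring B, creates C10 under control of C2 and sets C5. Deconjugative C7 hydroxylation and α-face reduction at C6 then deliver the 6β,7α-diol for the two different esters.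

Key step: step 9

Assumption: (4R,6R)-actinol, an industrial zeaxanthin intermediate, is taken as a commercial starting material; labdane numbering (C1–C20, α = face opposite the C10 methyl) is used for all compounds from 12 onwards.

Step 1
Reactants: 1 (4R,6R)-actinol [(4R,6R)-4-hydroxy-2,2,6-trimethylcyclohexan-1-one]
Product: 2 (4R,6R)-2,2,6-trimethyl-4-(triethylsilyloxy)cyclohexan-1-one
Conditions: TESCl, imidazole, CH2Cl2, 0 °C → rt
Reagents that add atoms: chlorotriethylsilane CC[Si](Cl)(CC)CC
Why: Silylation of the secondary alcohol masks the future C2 oxygen for the base- and metal-mediated steps without touching a stereocentre.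

Step 2
Reactants: 2 (4R,6R)-2,2,6-trimethyl-4-(triethylsilyloxy)cyclohexan-1-one
Product: 4 (R)-2,6,6-trimethyl-4-(triethylsilyloxy)cyclohex-1-en-1-yl trifluoromethanesulfonate, via potassium enolate 3 (not isolated)
Conditions: KHMDS, THF, −78 °C; PhNTf2, −78 → 0 °C
Reagents that add atoms: N-phenylbis(trifluoromethanesulfonimide) O=S(=O)(N(c1ccccc1)S(=O)(=O)C(F)(F)F)C(F)(F)F
Why: Enolisation is only possible towards the methyl-bearing α-carbon (the other is quaternary), so enolate O-triflation should give the tetrasubstituted enol triflate regiospecifically, the methine stereocentre being erased on purpose.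

Step 3
Reactants: 4 (R)-2,6,6-trimethyl-4-(triethylsilyloxy)cyclohex-1-en-1-yl trifluoromethanesulfonate
Product: 5 (R)-2,6,6-trimethyl-4-(triethylsilyloxy)cyclohex-1-ene-1-carbaldehyde
Conditions: Pd(PPh3)4 (cat.), CO (1 atm), Bu3SnH (slow addition), THF, 50 °C
Reagents that add atoms: carbon monoxide [C-]#[O+]
Why: Palladium-catalysed reductive carbonylation (formylation) of the vinyl triflate installs C6 as the aldehyde of a protected 3-hydroxy-β-cyclocitral.

Step 4
Reactants: 6 geraniol
Product: 7 geranyl tert-butyldiphenylsilyl ether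
Conditions: TBDPSCl, imidazole, DMF, rt
Reagents that add atoms: tert-butylchlorodiphenylsilane CC(C)(C)[Si](Cl)(c1ccccc1)c1ccccc1
Why: Silylation gives a C15 protecting group that is stable to organobarium, Lewis acid, enolate and acylation conditions and is removable at the end in the presence of esters.

Step 5
Reactants: 7 geranyl tert-butyldiphenylsilyl ether
Product: 8 (2E,6E)-8-(tert-butyldiphenylsilyloxy)-2,6-dimethylocta-2,6-dien-1-ol
Conditions: SeO2 (cat.), t-BuOOH, salicylic acid (cat.), CH2Cl2, 0 °C → rt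
Reagents that add atoms: selenium dioxide O=[Se]=O (catalytic oxygen carrier) and tert-butyl hydroperoxide CC(C)(C)OO (stoichiometric oxygen source)
Why: Selenium dioxide allylic oxidation (ene reaction then [2,3]-shift) is selective for the E-methyl group of the distal, more electron-rich trisubstituted olefin, giving the E-allylic alcohol that will become C7.

Step 6
Reactants: 8 (2E,6E)-8-(tert-butyldiphenylsilyloxy)-2,6-dimethylocta-2,6-dien-1-ol
Product: 10 tert-butyl{[(2E,6E)-8-chloro-3,7-dimethylocta-2,6-dien-1-yl]oxy}diphenylsilane, via allylic mesylate 9 (not isolated)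
Conditions: MsCl, 2,4,6-collidine, LiCl, DMF, 0 °C
Reagents that add atoms: lithium chloride [Li+].[Cl-]
Why: In situ mesylation followed by SN2 displacement with chloride should give the primary allylic chloride without allylic transposition or loss of E geometry.

Step 7
Reactants: 10 tert-butyl{[(2E,6E)-8-chloro-3,7-dimethylocta-2,6-dien-1-yl]oxy}diphenylsilane; 5 (R)-2,6,6-trimethyl-4-(triethylsilyloxy)cyclohex-1-ene-1-carbaldehyde
Product: 12 (3E,7E)-9-(tert-butyldiphenylsilyloxy)-3,7-dimethyl-1-[(R)-2,6,6-trimethyl-4-(triethylsilyloxy)cyclohex-1-en-1-yl]nona-3,7-dien-1-ol (mixture of C6 epimers), via allylbarium chloride 11 (not isolated)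
Conditions: BaI2, lithium biphenylide, THF, rt (activated barium); 10, −78 °C; then 5, −78 °C; aq. NH4Cl
Reagents that add atoms: none
Why: Barbier-type carbonyl allylation with an allylbarium reagent is expected to occur at the metal-bearing α-carbon with retention of olefin geometry, giving the linear C6–C7 adduct; the new C6 carbinol centre is formed unselectively and is removed in step 8.

Step 8
Reactants: 12 (3E,7E)-9-(tert-butyldiphenylsilyloxy)-3,7-dimethyl-1-[(R)-2,6,6-trimethyl-4-(triethylsilyloxy)cyclohex-1-en-1-yl]nona-3,7-dien-1-ol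
Product: 13 (3E,7E)-9-(tert-butyldiphenylsilyloxy)-3,7-dimethyl-1-[(R)-2,6,6-trimethyl-4-(triethylsilyloxy)cyclohex-1-en-1-yl]nona-3,7-dien-1-one
Conditions: Dess–Martin periodinane, NaHCO3, CH2Cl2, 0 °C
Reagents that add atoms: none
Why: Buffered Dess–Martin oxidation of the allylic alcohol should give the C6 ketone without moving the β,γ-olefin (C8=C9) into conjugation.

Step 9
Reactants: 13 (3E,7E)-9-(tert-butyldiphenylsilyloxy)-3,7-dimethyl-1-[(R)-2,6,6-trimethyl-4-(triethylsilyloxy)cyclohex-1-en-1-yl]nona-3,7-dien-1-one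
Product: 15 15-(tert-butyldiphenylsilyloxy)-2α-(triethylsilyloxy)labda-7,13E-dien-6-one (5α-H, 9α-H, 10β-CH3), via dichloroaluminium dienolate 14 (not isolated)
Conditions: MeAlCl2 (2.5 equiv), CH2Cl2, −78 → −30 °C; Et3N, then aq. Rochelle salt
Reagents that add atoms: none
Why: MeAlCl2 complexes the C6 carbonyl and makes C10, the β-carbon of the ring-A enone, electrophilic; the E-configured C8=C9 olefin attacks it through C9 in a chair-like transition state, and the tertiary C8 cation loses a C7 proton to an Al–CH3 group (methane) to leave the aluminium dienolate 14, which is protonated at C5 on work-up. The closest known reaction type is the Lewis-acid-promoted cation–olefin (Michael-type) cyclisation of enones onto unactivated olefins, that is, the second ring closure of a polyene cyclisation started from an enone. Ring B closes in a 6-endo-trig mode with respect to both the C8=C9 olefin and the C5=C10 enone. C10 is controlled by the C2 silyloxy stereocentre, because only C–C bond formation on the α-face leads to a ring-A chair with the C2–O bond and the new C10–C9 bond both equatorial, whereas β-attack needs an axial C9 or an axial silyloxy group syn to a C4 methyl; C9 (9α-H, erased in step 10) follows from the E-olefin in the chair, and C5 is set by α-face protonation of the enolate anti to the C10 and 4β methyl groups, which also gives the thermodynamically preferred trans-decalone. The step needs attack through C9 and not C8 (secured by formation of the tertiary cation), needs the distal C13=C14 olefin to stay out (it cannot reach C10 through a six-membered transition state, is inductively deactivated by the allylic silyloxy group, and proton loss from C7 should be fast) and needs the β,γ-olefin not to migrate before cyclisation (aprotic medium, low temperature, proton-scavenging Lewis acid).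

Step 10
Reactants: 15 15-(tert-butyldiphenylsilyloxy)-2α-(triethylsilyloxy)labda-7,13E-dien-6-one
Product: 17 15-(tert-butyldiphenylsilyloxy)-7α-hydroxy-2α-(triethylsilyloxy)labda-8,13E-dien-6-one, via potassium dienolate 16 (not isolated)
Conditions: t-BuOK, THF/t-BuOH, 0 °C; 3-phenyl-2-(phenylsulfonyl)oxaziridine, −78 °C; AcOH quench at −78 °C
Reagents that add atoms: 3-phenyl-2-(phenylsulfonyl)oxaziridine O=S(=O)(N1OC1c1ccccc1)c1ccccc1
Why: Equilibrating base should give the thermodynamic, fully substituted linear dienolate by γ-deprotonation at C9, and enolate hydroxylation by the N-sulfonyloxaziridine at the α-carbon C7 then moves the olefin to C8=C9 and sets 7α-OH, because the β-face is shielded by the axial C10 and 4β methyl groups.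

Step 11
Reactants: 17 15-(tert-butyldiphenylsilyloxy)-7α-hydroxy-2α-(triethylsilyloxy)labda-8,13E-dien-6-one
Product: 19 15-(tert-butyldiphenylsilyloxy)labda-8,13E-diene-2α,6β,7α-triol, via triethylsilyl ether diol 18 (not isolated)
Conditions: NaBH4, MeOH/THF, −20 → 0 °C; then AcOH/H2O, rt
Reagents that add atoms: none
Why: Borohydride reduction of the C6 ketone should occur from the α-face (the β-face is blocked by the syn-axial C10 and 4β methyl groups and the 7α-hydroxyl can direct hydride to the same face) to give the axial 6β-alcohol, and the mild aqueous acid of the work-up then cleaves the triethylsilyl ether while the TBDPS ether survives.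

Step 12
Reactants: 19 15-(tert-butyldiphenylsilyloxy)labda-8,13E-diene-2α,6β,7α-triol
Product: 20 2α,7α-diacetoxy-15-(tert-butyldiphenylsilyloxy)labda-8,13E-dien-6β-ol
Conditions: Ac2O, pyridine, DMAP (cat.), CH2Cl2, 0 °C → rt
Reagents that add atoms: acetic anhydride CC(=O)OC(C)=O
Why: DMAP-catalysed acetylation should esterify the equatorial 2α- and the allylic 7α-hydroxyl groups, whereas the 6β-hydroxyl, 1,3-diaxial to two methyl groups, is expected to stay free (steric differentiation).

Step 13
Reactants: 20 2α,7α-diacetoxy-15-(tert-butyldiphenylsilyloxy)labda-8,13E-dien-6β-ol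
Product: 22 2α,7α-diacetoxy-15-(tert-butyldiphenylsilyloxy)-6β-(3-methylbutanoyloxy)labda-8,13E-diene, via lithium 6β-alkoxide 21 (not isolated)
Conditions: LiHMDS, THF, −78 °C; 3-methylbutanoic anhydride, −78 → −20 °C
Reagents that add atoms: 3-methylbutanoic anhydride CC(C)CC(=O)OC(=O)CC(C)C
Why: Irreversible deprotonation to the lithium alkoxide followed by acylation with the anhydride (alkoxide acylation) should overcome the hindrance of the 6β-hydroxyl, while the trans-diaxial 7α-acetate cannot migrate and the low temperature protects both acetates.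

Step 14
Reactants: 22 2α,7α-diacetoxy-15-(tert-butyldiphenylsilyloxy)-6β-(3-methylbutanoyloxy)labda-8,13E-diene
Product: 23 2α,7α-diacetoxy-6β-(3-methylbutanoyloxy)labda-8,13E-dien-15-ol (CNP0257091.1)
Conditions: HF·pyridine, pyridine, THF, 0 °C → rt
Reagents that add atoms: none
Why: Buffered fluoride-mediated desilylation of the primary allylic silyl ether should free the 15-hydroxyl without hydrolysis or migration of the three esters.

Compound list
1 | (4R,6R)-4-hydroxy-2,2,6-trimethylcyclohexan-1-one [(4R,6R)-actinol] | O=C1C(C)(C)C[C@H](O)C[C@H]1C | starting material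
2 | (4R,6R)-2,2,6-trimethyl-4-(triethylsilyloxy)cyclohexan-1-one | O=C1C(C)(C)C[C@H](O[Si](CC)(CC)CC)C[C@H]1C | intermediate
3 | potassium (R)-2,6,6-trimethyl-4-(triethylsilyloxy)cyclohex-1-en-1-olate | CC1=C([O-])C(C)(C)C[C@H](O[Si](CC)(CC)CC)C1.[K+] | intermediate (not isolated)
4 | (R)-2,6,6-trimethyl-4-(triethylsilyloxy)cyclohex-1-en-1-yl trifluoromethanesulfonate | CC1=C(OS(=O)(=O)C(F)(F)F)C(C)(C)C[C@H](O[Si](CC)(CC)CC)C1 | intermediate
5 | (R)-2,6,6-trimethyl-4-(triethylsilyloxy)cyclohex-1-ene-1-carbaldehyde | CC1=C(C=O)C(C)(C)C[C@H](O[Si](CC)(CC)CC)C1 | intermediate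
6 | geraniol [(2E)-3,7-dimethylocta-2,6-dien-1-ol] | CC(C)=CCC/C(C)=C/CO | starting material
7 | geranyl tert-butyldiphenylsilyl ether | CC(C)=CCC/C(C)=C/CO[Si](c1ccccc1)(c1ccccc1)C(C)(C)C | intermediate
8 | (2E,6E)-8-(tert-butyldiphenylsilyloxy)-2,6-dimethylocta-2,6-dien-1-ol | OC/C(C)=C/CC/C(C)=C/CO[Si](c1ccccc1)(c1ccccc1)C(C)(C)C | intermediate
9 | (2E,6E)-8-(tert-butyldiphenylsilyloxy)-2,6-dimethylocta-2,6-dien-1-yl methanesulfonate | CS(=O)(=O)OC/C(C)=C/CC/C(C)=C/CO[Si](c1ccccc1)(c1ccccc1)C(C)(C)C | intermediate (not isolated)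
10 | tert-butyl{[(2E,6E)-8-chloro-3,7-dimethylocta-2,6-dien-1-yl]oxy}diphenylsilane | ClC/C(C)=C/CC/C(C)=C/CO[Si](c1ccccc1)(c1ccccc1)C(C)(C)C | intermediate
11 | [(2E,6E)-8-(tert-butyldiphenylsilyloxy)-2,6-dimethylocta-2,6-dien-1-yl]barium chloride | Cl[Ba]C/C(C)=C/CC/C(C)=C/CO[Si](c1ccccc1)(c1ccccc1)C(C)(C)C | intermediate (not isolated)
12 | (3E,7E)-9-(tert-butyldiphenylsilyloxy)-3,7-dimethyl-1-[(R)-2,6,6-trimethyl-4-(triethylsilyloxy)cyclohex-1-en-1-yl]nona-3,7-dien-1-ol (C6 epimers) | CC1=C(C(O)C/C(C)=C/CC/C(C)=C/CO[Si](c2ccccc2)(c2ccccc2)C(C)(C)C)C(C)(C)C[C@H](O[Si](CC)(CC)CC)C1 | intermediate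
13 | (3E,7E)-9-(tert-butyldiphenylsilyloxy)-3,7-dimethyl-1-[(R)-2,6,6-trimethyl-4-(triethylsilyloxy)cyclohex-1-en-1-yl]nona-3,7-dien-1-one | CC1=C(C(=O)C/C(C)=C/CC/C(C)=C/CO[Si](c2ccccc2)(c2ccccc2)C(C)(C)C)C(C)(C)C[C@H](O[Si](CC)(CC)CC)C1 | intermediate
14 | dichloroaluminium 15-(tert-butyldiphenylsilyloxy)-2α-(triethylsilyloxy)labda-5,7,13E-trien-6-olate (9α-H) | CC[Si](CC)(CC)O[C@H]1CC(C)(C)C2=C(O[Al](Cl)Cl)C=C(C)[C@H](CC/C(C)=C/CO[Si](c3ccccc3)(c3ccccc3)C(C)(C)C)[C@@]2(C)C1 | intermediate (not isolated)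
15 | 15-(tert-butyldiphenylsilyloxy)-2α-(triethylsilyloxy)labda-7,13E-dien-6-one (5α-H, 9α-H) | CC[Si](CC)(CC)O[C@H]1CC(C)(C)[C@@H]2C(=O)C=C(C)[C@H](CC/C(C)=C/CO[Si](c3ccccc3)(c3ccccc3)C(C)(C)C)[C@@]2(C)C1 | intermediate
16 | potassium 15-(tert-butyldiphenylsilyloxy)-2α-(triethylsilyloxy)labda-6,8,13E-trien-6-olate | CC[Si](CC)(CC)O[C@H]1CC(C)(C)[C@@H]2C([O-])=CC(C)=C(CC/C(C)=C/CO[Si](c3ccccc3)(c3ccccc3)C(C)(C)C)[C@@]2(C)C1.[K+] | intermediate (not isolated)
17 | 15-(tert-butyldiphenylsilyloxy)-7α-hydroxy-2α-(triethylsilyloxy)labda-8,13E-dien-6-one | CC[Si](CC)(CC)O[C@H]1CC(C)(C)[C@@H]2C(=O)[C@@H](O)C(C)=C(CC/C(C)=C/CO[Si](c3ccccc3)(c3ccccc3)C(C)(C)C)[C@@]2(C)C1 | intermediate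
18 | 15-(tert-butyldiphenylsilyloxy)-2α-(triethylsilyloxy)labda-8,13E-diene-6β,7α-diol | CC[Si](CC)(CC)O[C@H]1CC(C)(C)[C@@H]2[C@H](O)[C@@H](O)C(C)=C(CC/C(C)=C/CO[Si](c3ccccc3)(c3ccccc3)C(C)(C)C)[C@@]2(C)C1 | intermediate (not isolated)
19 | 15-(tert-butyldiphenylsilyloxy)labda-8,13E-diene-2α,6β,7α-triol | O[C@H]1CC(C)(C)[C@@H]2[C@H](O)[C@@H](O)C(C)=C(CC/C(C)=C/CO[Si](c3ccccc3)(c3ccccc3)C(C)(C)C)[C@@]2(C)C1 | intermediate
20 | 2α,7α-diacetoxy-15-(tert-butyldiphenylsilyloxy)labda-8,13E-dien-6β-ol | CC(=O)O[C@H]1CC(C)(C)[C@@H]2[C@H](O)[C@@H](OC(C)=O)C(C)=C(CC/C(C)=C/CO[Si](c3ccccc3)(c3ccccc3)C(C)(C)C)[C@@]2(C)C1 | intermediate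
21 | lithium 2α,7α-diacetoxy-15-(tert-butyldiphenylsilyloxy)labda-8,13E-dien-6β-olate | CC(=O)O[C@H]1CC(C)(C)[C@@H]2[C@H]([O-])[C@@H](OC(C)=O)C(C)=C(CC/C(C)=C/CO[Si](c3ccccc3)(c3ccccc3)C(C)(C)C)[C@@]2(C)C1.[Li+] | intermediate (not isolated)
22 | 2α,7α-diacetoxy-15-(tert-butyldiphenylsilyloxy)-6β-(3-methylbutanoyloxy)labda-8,13E-diene | CC(=O)O[C@H]1CC(C)(C)[C@@H]2[C@H](OC(=O)CC(C)C)[C@@H](OC(C)=O)C(C)=C(CC/C(C)=C/CO[Si](c3ccccc3)(c3ccccc3)C(C)(C)C)[C@@]2(C)C1 | intermediate
23 | 2α,7α-diacetoxy-6β-(3-methylbutanoyloxy)labda-8,13E-dien-15-ol (CNP0257091.1) | CC(=O)O[C@H]1CC(C)(C)[C@@H]2[C@H](OC(=O)CC(C)C)[C@@H](OC(C)=O)C(C)=C(CC/C(C)=C/CO)[C@@]2(C)C1 | target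

Total step count: 14. Longest linear sequence: 11 steps (steps 1–3 and 7–14 from actinol; the geraniol branch, steps 4–6 and 7–14, is equally long).

Steps most likely to fail

Step 9. The C8 cation may over-cyclise onto the distal C13=C14 olefin or undergo 1,2-shifts before it loses a proton, the twisted enone may be activated too weakly, or facial selectivity at C10 may be poor. Minor β,γ- or exocyclic olefin isomers of 15 would not matter, since step 10 funnels them through dienolate 16. The fallback replaces the cationic closure by a pericyclic one and sets out from 13. Soft enolisation towards the doubly activated C7 (TMSOTf, Et3N, CH2Cl2, 0 °C) should give the 2-silyloxy-triene, the (6E)-trimethylsilyl trienol ether F1, together with its 6Z isomer, which can be re-equilibrated with a trace of silyl triflate. Heating (toluene, 160–180 °C, sealed base-washed tube) should bring about a thermal disrotatory 6π-electrocyclisation that forms the C9–C10 bond without any cation and gives the bicyclic trimethylsilyl dienol ether F2. Methanolysis (K2CO3, MeOH, 0 °C) should then free the enone as the 9β-H epimer of 15, the epimeric enone F3, the configuration at C9 being dictated by disrotation of the 8E-triene. Under the conditions of step 10, F3 gives the same dienolate, so the fallback comes back to the route at 16.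

Step 10. Enolisation may occur at the wrong site (C5 or the C8 methyl group), and the α-ketol may isomerise under base. The fallback sets out from 15 and separates enolisation from oxidation. Equilibrating silylation (TMSOTf, Et3N, CH2Cl2, 0 °C → rt) should give the linear 6-trimethylsilyloxy-6,8-diene, the silyl dienol ether F4, which can be purified from regioisomers. Rubottom oxidation (dimethyldioxirane, CH2Cl2/acetone, −78 °C; citric acid work-up) on the electron-rich C6=C7 bond from the α-face then comes back to the route at 17.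

Step 7. The allylmetal may react through its γ-carbon (allylic transposition) or lose olefin geometry, and the activated barium is delicate to handle. The fallback uses a sulfone-stabilised, regiodefined allyl anion and sets out from 10 and 5. Displacement with PhSO2Na (DMF, rt) should give the allylic sulfone F5; deprotonation (n-BuLi, THF, −78 °C) and addition to 5 at the sulfonyl-bearing carbon gives the β-hydroxy sulfone F6 as a diastereomer mixture. Dess–Martin oxidation gives the β-keto sulfone F7, and reductive desulfonylation (SmI2, THF/MeOH, −78 °C) with α-protonation comes back to the route at 13, so that steps 7 and 8 are bypassed.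

Further compounds
F1 | step 9 | (6E,8E)-trimethylsilyl trienol ether of 13 [C10=C5–C6(OSiMe3)=C7–C8(CH3)=C9] | CC1=C(/C(O[Si](C)(C)C)=C\C(C)=C\CC/C(C)=C/CO[Si](c2ccccc2)(c2ccccc2)C(C)(C)C)C(C)(C)C[C@H](O[Si](CC)(CC)CC)C1
F2 | step 9 | 15-(tert-butyldiphenylsilyloxy)-2α-(triethylsilyloxy)-6-(trimethylsilyloxy)-9β-H-labda-5,7,13E-triene | CC[Si](CC)(CC)O[C@H]1CC(C)(C)C2=C(O[Si](C)(C)C)C=C(C)[C@@H](CC/C(C)=C/CO[Si](c3ccccc3)(c3ccccc3)C(C)(C)C)[C@@]2(C)C1
F3 | step 9 | 15-(tert-butyldiphenylsilyloxy)-2α-(triethylsilyloxy)-9β-H-labda-7,13E-dien-6-one (9-epimer of 15) | CC[Si](CC)(CC)O[C@H]1CC(C)(C)[C@@H]2C(=O)C=C(C)[C@@H](CC/C(C)=C/CO[Si](c3ccccc3)(c3ccccc3)C(C)(C)C)[C@@]2(C)C1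
F4 | step 10 | 15-(tert-butyldiphenylsilyloxy)-2α-(triethylsilyloxy)-6-(trimethylsilyloxy)labda-6,8,13E-triene | CC[Si](CC)(CC)O[C@H]1CC(C)(C)[C@@H]2C(O[Si](C)(C)C)=CC(C)=C(CC/C(C)=C/CO[Si](c3ccccc3)(c3ccccc3)C(C)(C)C)[C@@]2(C)C1
F5 | step 7 | {[(2E,6E)-8-(tert-butyldiphenylsilyloxy)-2,6-dimethylocta-2,6-dien-1-yl]sulfonyl}benzene | O=S(=O)(C/C(C)=C/CC/C(C)=C/CO[Si](c1ccccc1)(c1ccccc1)C(C)(C)C)c1ccccc1
F6 | step 7 | (3E,7E)-9-(tert-butyldiphenylsilyloxy)-3,7-dimethyl-2-(phenylsulfonyl)-1-[(R)-2,6,6-trimethyl-4-(triethylsilyloxy)cyclohex-1-en-1-yl]nona-3,7-dien-1-ol (diastereomer mixture) | CC1=C(C(O)C(/C(C)=C/CC/C(C)=C/CO[Si](c2ccccc2)(c2ccccc2)C(C)(C)C)S(=O)(=O)c2ccccc2)C(C)(C)C[C@H](O[Si](CC)(CC)CC)C1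
F7 | step 7 | (3E,7E)-9-(tert-butyldiphenylsilyloxy)-3,7-dimethyl-2-(phenylsulfonyl)-1-[(R)-2,6,6-trimethyl-4-(triethylsilyloxy)cyclohex-1-en-1-yl]nona-3,7-dien-1-one | CC1=C(C(=O)C(/C(C)=C/CC/C(C)=C/CO[Si](c2ccccc2)(c2ccccc2)C(C)(C)C)S(=O)(=O)c2ccccc2)C(C)(C)C[C@H](O[Si](CC)(CC)CC)C1
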